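The earlier runs and the new flask are simulated from invented constants, and the scatter is random.

At early times I compare first readings, in these runs of starting material (S) with coupling partner (R):

| flask | starting material | coupling partner | time |
|---|---|---|---|
| teal | 0.500 M | 1.50 M |  |
| ochre | 0.300 M | 1.30 M |  |
| amber | 1.00 M | 1.50 M |  |
| violet | 1.50 M | 3.00 M | 4.3 min |

| teal run: time / min | teal run: [product] / M | ochre run: time / min | ochre run: [product] / M | amber run: time / min | amber run: [product] / M |
|---|---|---|---|---|---|
| 0.72 | 0.057 | 0.72 | 0.034 | 0.72 | 0.114 |
| 1.4 | 0.111 | 1.4 | 0.052 | 1.4 | 0.199 |
| 2.1 | 0.151 | 2.1 | 0.093 | 2.1 | 0.281 |
| 2.9 | 0.201 | 2.9 | 0.109 | 2.9 | 0.354 |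
| 3.6 | 0.228 | 3.6 | 0.132 | 3.6 | 0.415 |
| 4.3 | 0.258 | 4.3 | 0.150 | 4.3 | 0.461 |

(standard deviation of a reading: 0.004 M)

- Overall: starting material + coupling partner -> product.
- Constant volume, constant temperature.
- What is held in complexes is read along with the free species.
- "The second partner" is coupling partner.
- An order is taken over about fifteen percent of the charge, up and down.

1. the power of [coupling partner] that the first rate follows, about the charge of the teal run; measure it at two percent of starting material made into product
2. the power of [starting material] that the first rate follows, about the charge of the teal run; measure it at two percent of starting material made into product (one fixed amount of product, the same in the runs compared)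
3. the ochre run starts with 0.200 M less of starting material and of coupling partner than the teal run, and with no product. Compared where both hold the same amount of starting material, once fifteen percent of what the ochre run was charged with has turned into product, is the ochre run faster, slower or alike (within a tenth)?
4. product in the violet run at 4.3 min, as a share of the starting material charged

At 0.72 min, the amber run, charged with 1.00 M of S, reads 2.00 times as much product as the teal run, charged with 0.500 M of S and the same R, so these two readings put the power in S near 1.00. The ochre run is charged with 13.3 % less R than the teal run, and its first reading scatters by 11.8 %, so I read no power in R from it. I take a power of 1 in each, rate = κ·S·R, and test that below.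

Each flask holds less S than R, so S is the limiting reagent. Each product takes one S and one R, so the excess E = R − S stays at its charged value. The ratio R/S then climbs exponentially, and the logarithm of its rise over the charged ratio is one dimensionless number, N = κ·E·t. The share made follows as (e^N − 1)/(e^N − charged S/R).

The teal run, with E = 1.00 M, reads 0.258 M of product at 4.3 min, when R/S has risen by a factor of 1.71. That reading gives κ = 0.125 L mol⁻¹ min⁻¹, the pair's second-order constant. For the violet run, N = 0.805, so I commit to 71.2 %.

The ochre run has the teal run's E and starts where the teal run has made 0.200 M, which the teal run reads at about 2.9 min. Both then hold the same S and R, so I expect them alike. Was one number enough? For the ochre run, κ gives 0.144 M of product at 4.3 min, and the reading is 0.150 M. For the amber run it gives 0.480 M at 4.3 min, but the reading is lower than that, 0.461 M, which is 4.80 standard deviations of a reading.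

The forecast gives 0.7 in R, 0.9 in S, alike (“no visible product or history effect”) and 57 % for violet, where I hold a power near 1 and 71.2 %.

The flask gives 1.1 in R, 0.95 in S, alike, and 70.1 % for violet, 1.1 percentage points below my share.

    starting material + 2 coupling partner → product + coupling partner (1.956 L² mol⁻² min⁻¹)
    2 coupling partner ⇌ idle reagent dimer, settled at all times (4.530 L mol⁻¹)
    starting material + coupling partner ⇌ idle substrate-reagent adduct, settled at all times (0.7170 L mol⁻¹)

The fit with main steps alone puts the violet run at 83.0 %. On the amber run, κ gives a quarter of the charge at 1.69 min, and the amber run reaches it at 1.83 min.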